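**Retrosynthetic overview**

1. Target 14 ← global O-debenzylation of its hexabenzyl ether 13.
2. 13 ← one [3+2] cycloaddition that cuts the oxolane at C2–C3 and C4–C5: carbonyl ylide 12 (from C–C cleavage of stilbene oxide 10) + Z-enedione 7.
3. Enabling feature: in the oxolane ring (O1, C2–C5) the C2–O1–C5 bis-benzylic ether flanked by two electron-rich 4-oxyphenyl groups is a stabilised carbonyl ylide, and C3–C4 with two cis aroyl groups is a Z-enedione. Because the ring is meso (2,5-cis, 3,4-cis, 2,3-trans), one symmetric W-shaped ylide and one symmetric Z-alkene set all four stereocentres.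
4. 10 ← epoxidation of E-stilbene 9 ← McMurry coupling of aldehyde 8. 7 ← oxidative opening of furan 5 ← Paal–Knorr of 1,4-diketone 4 ← oxidative enolate homocoupling of ketone 2 ← benzylation of 1.
5. Ring order: furan (temporary, step 3), oxirane (temporary, step 6), then the oxolane, the only ring of the target that is built (step 7).

Key step: step 7

Assumption (stereochemistry): the descriptors of the target describe the achiral meso isomer (2R,3R,4S,5S), with the aryl groups at C2/C5 cis, the aroyl groups at C3/C4 cis, and C2/C3 and C4/C5 trans. A racemic epoxide therefore suffices and no absolute stereocontrol is needed.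

**Route**

Step 1
Reactants: 1 2',4'-dihydroxyacetophenone
Product: 2 1-[2,4-bis(benzyloxy)phenyl]ethanone
Conditions: BnBr (2.5 equiv), K2CO3 (3 equiv), DMF, 80 °C
Reagents that add atoms: benzyl bromide, BrCc1ccccc1
Why: Williamson ether synthesis under forcing conditions alkylates both phenols, including the hydrogen-bonded 2-OH, which would otherwise add intramolecularly (oxa-Michael) to the later enedione.

Step 2
Reactants: 2 1-[2,4-bis(benzyloxy)phenyl]ethanone (two molecules)
Product: 4 1,4-bis[2,4-bis(benzyloxy)phenyl]butane-1,4-dione, via lithium enolate 3 (not isolated)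
Conditions: LiN(iPr)2 (LDA, 1.05 equiv), THF, −78 °C; then CuCl2 (1.1 equiv) in DMF, −78 °C to rt
Reagents that add atoms: none
Why: Oxidative homocoupling of a ketone lithium enolate by CuCl2 (single-electron oxidation by divalent copper, then C–C coupling) joins two α-carbons of like polarity and is established for aryl methyl ketones; no stereocentre is formed.

Step 3
Reactants: 4 1,4-bis[2,4-bis(benzyloxy)phenyl]butane-1,4-dione
Product: 5 2,5-bis[2,4-bis(benzyloxy)phenyl]furan
Conditions: TsOH·H2O (10 mol%), toluene, reflux, Dean–Stark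
Reagents that add atoms: none
Why: Paal–Knorr furan synthesis (acid-catalysed cyclodehydration of a 1,4-diketone) is driven by aromatisation and azeotropic removal of water, and benzyl aryl ethers tolerate catalytic TsOH.

Step 4
Reactants: 5 2,5-bis[2,4-bis(benzyloxy)phenyl]furan
Product: 7 (Z)-1,4-bis[2,4-bis(benzyloxy)phenyl]but-2-ene-1,4-dione, via furan 2,3-epoxide 6 (not isolated)
Conditions: DMDO (1.05 equiv, acetone solution), CH2Cl2/acetone, −20 to 0 °C, dark; evaporation, crystallisation without acid contact
Reagents that add atoms: dimethyldioxirane (DMDO), CC1(C)OO1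
Why: Oxidative ring opening of a 2,5-disubstituted furan: the dioxirane epoxidises one furan C=C to 6, which opens to the cis-enedione, so the Z geometry is inherited from the ring, and the neutral medium avoids acid-catalysed Z-to-E isomerisation.

Step 5
Reactants: 8 4-(benzyloxy)benzaldehyde (two molecules)
Product: 9 (E)-4,4'-bis(benzyloxy)stilbene
Conditions: TiCl4, Zn dust, THF, 0 °C then reflux
Reagents that add atoms: none
Why: McMurry reductive homocoupling of an aryl aldehyde by low-valent titanium should give the thermodynamically preferred E-stilbene, and aryl benzyl ethers are tolerated.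

Step 6
Reactants: 9 (E)-4,4'-bis(benzyloxy)stilbene
Product: 10 trans-2,3-bis[4-(benzyloxy)phenyl]oxirane (racemic, 2R*,3R*)
Conditions: DMDO (1.2 equiv, acetone solution), CH2Cl2, 0 °C; evaporation, quick filtration through basic alumina
Reagents that add atoms: dimethyldioxirane (DMDO), CC1(C)OO1
Why: Concerted syn oxygen transfer from the dioxirane (alkene epoxidation) to the E-alkene gives the trans-oxirane stereospecifically as a racemate, and the acid-free conditions spare the acid-labile 4-alkoxyaryl epoxide from Meinwald rearrangement.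

Step 7
Reactants: 10 trans-2,3-bis[4-(benzyloxy)phenyl]oxirane (racemic, slight excess); 7 (Z)-1,4-bis[2,4-bis(benzyloxy)phenyl]but-2-ene-1,4-dione
Product: 13 meso-[(2R,3R,4S,5S)-2,5-bis[4-(benzyloxy)phenyl]oxolane-3,4-diyl]bis{[2,4-bis(benzyloxy)phenyl]methanone}, via ring-opened radical cation 11 (not isolated), via carbonyl ylide 12 (not isolated)
Conditions: 9-mesityl-10-methylacridinium tetrafluoroborate (5 mol%), blue LEDs (450 nm), degassed MeCN/CH2Cl2 (1:1), Ar, 20 °C
Reagents that add atoms: none
Why: The excited acridinium oxidises an electron-rich 4-benzyloxyphenyl ring of 10 by single-electron transfer, the strained oxirane C–C bond of the radical cation cleaves to the 2-oxa-allyl radical cation 11, and back electron transfer from the acridinyl radical regenerates the catalyst and gives the planar exo,exo (W-shaped) carbonyl ylide 12. The closest known reaction type is the photoinduced-electron-transfer-sensitised carbonyl ylide 1,3-dipolar cycloaddition of 2,3-diaryloxiranes with electron-poor alkenes such as maleates, maleonitrile and acrylonitrile, which gives 2,5-cis-diaryltetrahydrofurans. The oxolane ring closes by a concerted suprafacial [3+2] (4π+2π) cycloaddition of the electron-rich ylide across the electron-poor C=C of 7, forming C2–C3 and C4–C5 together and in preference to addition across the aryl ketone C=O. C2 and C5 are controlled by the W geometry of the ylide (both aryl groups exo, hence 2,5-cis), C3 and C4 by the Z geometry of 7 (suprafacial addition, hence 3,4-cis), and the 2,3-trans/4,5-trans relationship by an exo approach in which the aroyl groups point away from the ylide oxygen and lie under the inward hydrogens, not under the aryl groups. The step needs retention of the Z geometry of 7 and exo over endo selectivity: the first should hold because 7 does not absorb at 450 nm and the acridinyl radical is too weak a reductant to form the enedione radical anion, the second because the bulky, twisted ortho-substituted aroyl groups would clash with the aryl groups in the endo mode. The adduct is meso, so no enantiocontrol is required, and oxygen is excluded to prevent trapping of the ylide as an ozonide.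

Step 8
Reactants: 13 meso-[(2R,3R,4S,5S)-2,5-bis[4-(benzyloxy)phenyl]oxolane-3,4-diyl]bis{[2,4-bis(benzyloxy)phenyl]methanone}
Product: 14 meso-[(2R,3R,4S,5S)-2,5-bis(4-hydroxyphenyl)oxolane-3,4-diyl]bis[(2,4-dihydroxyphenyl)methanone] (CNP0237262.1)
Conditions: H2 (1 atm), 10% Pd/C, EtOAc/THF, rt, stopped at full debenzylation
Reagents that add atoms: none
Why: Catalytic hydrogenolysis cleaves the six benzyl aryl ethers under neutral conditions, avoiding base (retro-oxa-Michael opening or epimerisation at C3/C4) and acid (ionisation at C2/C5); phenol benzyl ethers should cleave faster than the ring benzylic C–O bonds or the aryl ketones, and no stereocentre is touched.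

**Compound list**

1 | 2',4'-dihydroxyacetophenone | CC(=O)c1ccc(O)cc1O | starting material
2 | 1-[2,4-bis(benzyloxy)phenyl]ethanone | CC(=O)c1ccc(OCc2ccccc2)cc1OCc1ccccc1 | intermediate
3 | lithium enolate of 2 (not isolated) | [Li]OC(=C)c1ccc(OCc2ccccc2)cc1OCc1ccccc1 | intermediate
4 | 1,4-bis[2,4-bis(benzyloxy)phenyl]butane-1,4-dione | O=C(CCC(=O)c1ccc(OCc2ccccc2)cc1OCc1ccccc1)c1ccc(OCc2ccccc2)cc1OCc1ccccc1 | intermediate
5 | 2,5-bis[2,4-bis(benzyloxy)phenyl]furan | c1cc(-c2ccc(OCc3ccccc3)cc2OCc2ccccc2)oc1-c1ccc(OCc2ccccc2)cc1OCc1ccccc1 | intermediate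
6 | furan 2,3-epoxide of 5, 1,3-bis[2,4-bis(benzyloxy)phenyl]-2,6-dioxabicyclo[3.1.0]hex-3-ene (cis-fused, racemic, not isolated) | C(c1ccccc1)Oc1ccc(c(OCc2ccccc2)c1)[C@]12O[C@H]1C=C(O2)c1ccc(OCc2ccccc2)cc1OCc1ccccc1 | intermediate
7 | (Z)-1,4-bis[2,4-bis(benzyloxy)phenyl]but-2-ene-1,4-dione | O=C(/C=C\C(=O)c1ccc(OCc2ccccc2)cc1OCc1ccccc1)c1ccc(OCc2ccccc2)cc1OCc1ccccc1 | intermediate
8 | 4-(benzyloxy)benzaldehyde | O=Cc1ccc(OCc2ccccc2)cc1 | starting material
9 | (E)-4,4'-bis(benzyloxy)stilbene | c1ccc(COc2ccc(/C=C/c3ccc(OCc4ccccc4)cc3)cc2)cc1 | intermediate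
10 | trans-2,3-bis[4-(benzyloxy)phenyl]oxirane (racemic; S,S enantiomer drawn) | c1ccc(COc2ccc([C@@H]3O[C@H]3c3ccc(OCc4ccccc4)cc3)cc2)cc1 | intermediate
11 | ring-opened 2-oxa-allyl radical cation of 10 (not isolated) | c1ccc(COc2ccc(/C=[O+]/[CH]c3ccc(OCc4ccccc4)cc3)cc2)cc1 | intermediate
12 | exo,exo (W-shaped) carbonyl ylide, bis[4-(benzyloxy)benzylidene]oxonium ylide (not isolated) | c1ccc(COc2ccc(/C=[O+]/[CH-]c3ccc(OCc4ccccc4)cc3)cc2)cc1 | intermediate
13 | meso-[(2R,3R,4S,5S)-2,5-bis[4-(benzyloxy)phenyl]oxolane-3,4-diyl]bis{[2,4-bis(benzyloxy)phenyl]methanone} | O=C(c1ccc(OCc2ccccc2)cc1OCc1ccccc1)[C@@H]1[C@H](C(=O)c2ccc(OCc3ccccc3)cc2OCc2ccccc2)[C@@H](c2ccc(OCc3ccccc3)cc2)O[C@H]1c1ccc(OCc2ccccc2)cc1 | intermediate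
14 | meso-[(2R,3R,4S,5S)-2,5-bis(4-hydroxyphenyl)oxolane-3,4-diyl]bis[(2,4-dihydroxyphenyl)methanone] (CNP0237262.1) | O=C(c1ccc(O)cc1O)[C@@H]1[C@H](C(=O)c2ccc(O)cc2O)[C@@H](c2ccc(O)cc2)O[C@H]1c1ccc(O)cc1 | target

**Step count and risks**

Total step count: 8. Longest linear sequence: 6 steps (steps 1, 2, 3, 4, 7, 8); the epoxide branch (steps 5, 6) joins at step 7.

Steps most likely to fail:

Step 7. The process at risk is loss of the Z geometry of 7 in the photoredox medium (energy transfer or radical-ion-catalysed isomerisation) before cycloaddition, which would place the aroyl groups trans. Oxidative degradation of the electron-rich adduct on prolonged irradiation and some endo approach are further risks. The fallback sets out from 8 and 7 and comes back at 13; it generates the same ylide 12 in the dark by a metal carbene route. Aldehyde 8 is condensed with p-toluenesulfonyl hydrazide (MeOH, rt) to 4-(benzyloxy)benzaldehyde N-tosylhydrazone F1. NaOMe converts it to the sodium salt of the tosylhydrazone F2. Warming F2 to 40 °C with BnEt3NCl in 1,4-dioxane releases 4-(benzyloxy)phenyldiazomethane F3 in the flask. Rh2(OAc)4 (1 mol%) turns F3 into a rhodium carbene, which is captured by the carbonyl oxygen of a second molecule of 8 to give ylide 12, and 12 is trapped by 7 to give 13 (three-component carbonyl ylide cycloaddition).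

Step 8. The process at risk is over-reduction: hydrogenolysis of the ring benzylic C2–O/C5–O bonds once the para-phenols are free, or reduction of the aryl ketones. The fallback sets out from 13 and comes back at 14. It is a non-reductive Lewis acid debenzylation with BCl3 and pentamethylbenzene as a non-basic benzyl cation scavenger in CH2Cl2 at −78 °C, followed by a methanol quench. No hydrogen or metal surface is involved; this fallback makes no new compound (F0).

Step 4. The process at risk is over-oxidation of the electron-rich resorcinol rings by the dioxirane, or Z-to-E isomerisation of the enedione during isolation. The fallback sets out from 4 and comes back at 7, bypassing the furan. Diketone 4 is mono-brominated at one α-carbon with CuBr2 (EtOAc/CHCl3, reflux) to 2-bromo-1,4-bis[2,4-bis(benzyloxy)phenyl]butane-1,4-dione F4. Et3N in CH2Cl2 eliminates HBr to (E)-1,4-bis[2,4-bis(benzyloxy)phenyl]but-2-ene-1,4-dione F5. Irradiation of the coloured E isomer with visible light (about 420 nm, EtOAc), where the colourless Z isomer does not absorb, should drive the E-to-Z photoisomerisation to 7.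

**Further compounds**

F1 | step 7 | 4-(benzyloxy)benzaldehyde N-tosylhydrazone (E) | Cc1ccc(cc1)S(=O)(=O)N/N=C/c1ccc(OCc2ccccc2)cc1
F2 | step 7 | sodium salt of the tosylhydrazone | Cc1ccc(cc1)S(=O)(=O)[N-]/N=C/c1ccc(OCc2ccccc2)cc1.[Na+]
F3 | step 7 | 4-(benzyloxy)phenyldiazomethane | [N-]=[N+]=Cc1ccc(OCc2ccccc2)cc1
F0 | step 8 | none | none
F4 | step 4 | 2-bromo-1,4-bis[2,4-bis(benzyloxy)phenyl]butane-1,4-dione (racemic) | O=C(CC(Br)C(=O)c1ccc(OCc2ccccc2)cc1OCc1ccccc1)c1ccc(OCc2ccccc2)cc1OCc1ccccc1
F5 | step 4 | (E)-1,4-bis[2,4-bis(benzyloxy)phenyl]but-2-ene-1,4-dione | O=C(/C=C/C(=O)c1ccc(OCc2ccccc2)cc1OCc1ccccc1)c1ccc(OCc2ccccc2)cc1OCc1ccccc1
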